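Amounts first: the flask is charged with c(starting material) = 2.0 M and read at 4.0 h; that charge lies between the grey and ochre charges.

| flask | starting material | remark | time |
|---|---|---|---|
| grey | 1.3 M | run made earlier |  |
| ochre | 3 M | run made earlier |  |
| flask | 2.0 M |  | 4.0 h |
- grey (time / h: target / %, crystals / %): 0.333: 7.0, 2.5; 1.00: 14.9, 11.2; 1.50: 20.3, 16.9; 2.50: 29.4, 26.2; 4.00: 39.8, 35.9; 5.00: 43.7, 40.8
- ochre (time / h: target / %, crystals / %): 0.417: 9.4, 6.4; 0.667: 13.8, 11.1; 1.00: 19.2, 16.7; 2.00: 33.6, 30.5; 3.00: 44.6, 42.6; 5.00: 59.9, 58.3

(standard deviation of a reading: 0.3 percentage points)
1. how much target and crystals together there is at 4.0 h, in percent of the starting material charged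
2. concentration of target in solution at 4.0 h, in percent of saturation
- target is meant together with its crystals
- solid, in amounts per volume of the solution: crystals

Don't count the target made; count what is not target, and ask how long that part takes to halve. The grey run at 4.00 h still has 60.2% not target, a half-life of 5.46 h. The ochre run has no reading at that time, but its readings at 3.00 h and 5.00 h stand either side of it, and their half-lives average 3.66 h, shorter than grey's, so between these two runs the half-life falls as the charge rises. Grey's was 4.30 h at 1.00 h, so I use late readings. Reading between them on a logarithmic scale of charge, I get the apparent first-order half-life of the flask, 4.44 h. Two times now matter, this one and 4.0 h. Their ratio, 0.901 halvings, leaves 53.6%, so my yield is 46.4%.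

The forecast gives a yield of 46.2%, slightly below mine, and a dissolved target at 113% of saturation, noting that “no simple law fits exactly”.

The flask gives 47.8% and 134%: the yield is within tolerance, the saturation 21 percentage points above the forecast, with dissolved c(target) at 45.6 mM against a saturation of 34 mM.

    starting material ⇌ target (K = 0.0700, k = 0.370 h⁻¹)
    target ⇌ isomer of the product A (K = 0.360, k = 0.290 h⁻¹)
    isomer of the product A ⇌ isomer of the product B (K = 0.470, k = 0.130 h⁻¹)
    isomer of the product B ⇌ starting material (k = 0.430 h⁻¹)
    crystals ⇌ target, rate k5*(cs5 - [target]) while solid is left; crystals form when [target] > cs5 (solubility = 34.0 mM, k = 12.0 h⁻¹)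

The same charge read at 2.5 h is 0.563 halvings, so a half-life of 4.44 h leaves 67.7% not target; that neighbouring flask has 64.5% not target.

All runs come from a simulation for substances that don't exist, noise included.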